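**Retrosynthetic overview**

1. The cyclohexene that joins the two halves is cut last (C2–C4′ and C14–C15′): a Diels–Alder addition of dehydrozaluzanin C (dienophile, C4′=C15′) to an 8β-silyloxy guaia-1,4(15),10(14),11(13)-tetraen-3-one (diene C2=C1–C10=C14), made in the flask by Saegusa–Ito oxidation.
2. Both halves go back to one tricyclic lactone. Its 8β-oxygen is kept for the diene half and removed (elimination, copper hydride) for the dienophile half.
3. That lactone is made in one operation from a monocyclic cycloheptene enyne acid by a gold-catalysed carboxy-cyclization. It forms C4–C5 and O–C6, closing the cyclopentane and the γ-lactone and setting C5 and C6.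
4. Feature used: in each half C4 (with its methylene C15) is bonded to C5, the next carbon C6 carries the lactone oxygen, and C12 hangs on C7 through C11. The array C15=C4–C5–C6–O is what alkyne C4≡C15 leaves when it adds to ring alkene C5=C6 and the C7 acetic acid captures C6.
5. The cycloheptene comes from 8-oxabicyclo[3.2.1]oct-6-en-3-one: exo alkylation sets C1, syn ring opening sets C7 and turns the bridge oxygen into the 8β-hydroxyl. Ring order: seven-membered ring (bought), cyclopentane and lactone together (key step), cyclohexene (last).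

Key step: step 8

Numbering: guaiane numbering is used for every intermediate. C1 and C5–C10 are the seven-membered ring, C2–C4 complete the cyclopentane, C11–C12 are the lactone carbons, C13 its methylene, C14 sits on C10, C15 on C4. Primes mark the dienophile-derived half. β is the face of the oxygen bridge of the bicyclic ketone, which becomes the face of C11 on C7.

Assumptions: 8-oxabicyclo[3.2.1]oct-6-en-3-one is bought. The (R,R)-lithium amide in step 2 is taken as the matched antipode by analogy with the parent meso compound; the mirror-image reagent would be used if the sense proves opposite. In step 4, the Tol-BINAP antipode that furnishes 7 is the one used.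

**Route**

Step 1
Reactants: 1 4-(trimethylsilyl)but-3-yn-1-ol
Product: 2 4-(trimethylsilyl)but-3-yn-1-yl trifluoromethanesulfonate
Conditions: Tf2O, pyridine, CH2Cl2, −20 °C
Reagents that add atoms: trifluoromethanesulfonic anhydride, O=S(=O)(OS(=O)(=O)C(F)(F)F)C(F)(F)F
Why: Sulfonylation of a primary alcohol gives a triflate reactive enough for ketone-enolate alkylation at low temperature; no stereocenter is involved.

Step 2
Reactants: 3 8-oxabicyclo[3.2.1]oct-6-en-3-one; 2 4-(trimethylsilyl)but-3-yn-1-yl trifluoromethanesulfonate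
Product: 4 2-[4-(trimethylsilyl)but-3-ynyl]-8-oxabicyclo[3.2.1]oct-6-en-3-one (chain axial on the face of the oxygen bridge; C1 β)
Conditions: bis[(R)-1-phenylethyl]amine, n-BuLi, LiCl, THF, −100 °C; then 2, −100 → −40 °C
Reagents that add atoms: none
Why: Desymmetrizing deprotonation of the meso ketone by a chiral lithium amide followed by enolate C-alkylation: the base chooses between the enantiotopic α-protons (absolute configuration) and the triflate enters on the exo face beside the one-atom oxygen bridge, which sets C1 with the chain axial and syn to the bridge.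

Step 3
Reactants: 4 2-[4-(trimethylsilyl)but-3-ynyl]-8-oxabicyclo[3.2.1]oct-6-en-3-one
Product: 5 ethylene ketal of 4 (dioxolane at C10)
Conditions: TMSOCH2CH2OTMS, TMSOTf (cat.), CH2Cl2, −78 °C
Reagents that add atoms: 1,2-bis(trimethylsilyloxy)ethane, C[Si](C)(C)OCCO[Si](C)(C)C
Why: Silyl-triflate-catalysed dioxolane formation under aprotic conditions masks the C10 ketone for the organometallic step without enolization, so the axial C1 substituent is not epimerized.

Step 4
Reactants: 5 ethylene ketal of 4; 6 (1,3-dioxolan-2-ylmethyl)magnesium bromide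
Product: 8 cyclohept-5-ene with 1β-but-3-ynyl; 7β-(1,3-dioxolan-2-ylmethyl); 8β-hydroxyl; C10 ethylene ketal, via TMS-alkyne cycloheptenol 7 (not isolated)
Conditions: 6 (2.4 equiv), ZnCl2 (1.2 equiv), THF, 0 °C; then 5, Pd(MeCN)2Cl2 (5 mol %), Tol-BINAP (6 mol %, antipode chosen for alkylation at C7), Zn(OTf)2 (10 mol %), ClCH2CH2Cl, 60 °C; aq NH4Cl; then K2CO3 (cat.), MeOH, rt
Reagents that add atoms: none
Why: Palladium-catalysed alkylative ring opening of an oxabicyclic alkene by a diorganozinc (exo syn-carbopalladation, then β-oxygen elimination) should place the alkyl group on C7 on the face of the former bridge, so C7 and the freed C8 hydroxyl are cis, while the matched chiral ligand chooses C7 over C6 as it chooses between the enantiotopic alkene carbons of the parent meso ketal; methanolysis then frees the terminal alkyne.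

Step 5
Reactants: 8 cycloheptenol from step 4
Product: 9 8-O-tert-butyldimethylsilyl ether of 8
Conditions: TBSOTf, 2,6-lutidine, CH2Cl2, −78 °C
Reagents that add atoms: tert-butyldimethylsilyl trifluoromethanesulfonate, CC(C)(C)[Si](C)(C)OS(=O)(=O)C(F)(F)F
Why: Silylation of the hindered secondary alcohol at low temperature, where the two dioxolanes are not attacked; no stereocenter changes.

Step 6
Reactants: 9 8-O-TBS ether of 8
Product: 11 aldehyde (7β-CH2CHO; C10 ketal and 8β-OTBS kept), via collidinium salt 10 (not isolated)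
Conditions: TESOTf, 2,4,6-collidine, CH2Cl2, 0 °C; then H2O
Reagents that add atoms: water, O
Why: Silyl triflate and collidine turn only the aldehyde-derived dioxolane into an N,O-acetal collidinium salt that water hydrolyses to the aldehyde, a known chemoselective acetal cleavage that leaves the ketone-derived dioxolane and the silyl ether untouched.

Step 7
Reactants: 11 aldehyde
Product: 12 enyne acid (7β-CH2CO2H; 1β-but-3-ynyl; 8β-OTBS; C5=C6; C10 ketal)
Conditions: NaClO2, NaH2PO4, 2-methyl-2-butene, t-BuOH/H2O, 0 °C → rt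
Reagents that add atoms: sodium chlorite, [Na+].[O-]Cl=O
Why: Pinnick oxidation takes the aldehyde to the acid under buffered conditions that spare the alkyne, the ring alkene, the ketal and the silyl ether.

Step 8
Reactants: 12 enyne acid
Product: 13 8β-(TBSO)-10,10-ethylenedioxy-13,14-dinorguai-4(15)-en-12,6α-olide (1α-H; 5α-H; 6β-H; 7α-H)
Conditions: [Au(NCMe){P(t-Bu)2(biphenyl-2-yl)}]SbF6 (5 mol %), CH2Cl2, −20 °C → rt
Reagents that add atoms: none
Why: Proposed new method: the cationic monovalent gold catalyst activates the terminal alkyne C4≡C15, the ring alkene C5=C6 attacks through C5 to give a cyclopropyl gold carbene, the carboxylic acid opens it at C6 on the face opposite to the new C4–C5 bond, and protodeauration of the alkenyl gold leaves the exocyclic methylene C4=C15. The closest known reaction type is the gold-catalysed alkoxy- or carboxy-cyclization of 1,6-enynes (nucleophile-terminated enyne cyclization); new here are an endocyclic secondary alkene and a trans-fused lactone as the outcome. The cyclopentane (C1–C5) closes 5-exo-dig through C4–C5 and the γ-lactone closes 5-exo-tet through O–C6. C5 is controlled by the tether: the butynyl chain lies on the β face of C1, so C4 can only reach the β face of C5 (cis-fused hydroazulene, H5 α); C6 is controlled by the stereospecific anti addition, oxygen entering α (H6 β), which with the fixed C7 gives the trans lactone. The step needs exo over endo closure and lactone capture over skeletal rearrangement: the terminal alkyne on an all-carbon three-atom tether favours exo closure, the acid is held two atoms from C6 and can reach its α face from a pseudo-equatorial position on the flexible seven-membered ring, and the only other π-system (C10) is masked as the ketal, which also prevents epimerization at C1.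

Step 9
Reactants: 13 tricyclic lactone ketal
Product: 14 8β-(TBSO)-10-oxo-13,14-dinorguai-4(15)-en-12,6α-olide
Conditions: PPTS (cat.), acetone/H2O, 50 °C
Reagents that add atoms: water, O
Why: Mild acid-catalysed ketal hydrolysis frees the C10 ketone after the ring alkene has been consumed, so no conjugation can occur, and the silyl ether and exocyclic alkene tolerate PPTS.

Step 10
Reactants: 14 keto lactone
Product: 15 8β-(TBSO)-13-norguaia-4(15),10(14)-dien-12,6α-olide
Conditions: Zn, CH2Br2, TiCl4, THF/CH2Cl2, 0 °C → rt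
Reagents that add atoms: dibromomethane, BrCBr
Why: Takai–Lombardo methylenation is non-basic, so the ring-fusion center C1 is not epimerized, the β-silyloxy group is not eliminated and the lactone is not attacked.

Step 11
Reactants: 15 diene lactone
Product: 18 8β-(TBSO)-dehydrocostus lactone, via Mannich base 16 (not isolated), via trimethylammonium iodide 17 (not isolated)
Conditions: LiN(i-Pr)2, THF, −78 °C; Me2N=CH2 I (Eschenmoser's salt), −78 °C → rt; then MeI, MeOH, rt; then aq NaHCO3, CH2Cl2
Reagents that add atoms: dimethylmethylideneammonium iodide, C=[N+](C)C.[I-]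
Why: Lactone enolate Mannich reaction followed by quaternization and Hofmann-type elimination installs the α-methylene group; the temporary C11 stereocenter (drawn as the epimer from attack anti to the 8β-silyloxy group) is destroyed.

Step 12
Reactants: 18 8β-(TBSO)-dehydrocostus lactone
Product: 19 3α-hydroxy-8β-(TBSO)-dehydrocostus lactone
Conditions: SeO2 (cat.), t-BuOOH, CH2Cl2, rt
Reagents that add atoms: tert-butyl hydroperoxide, CC(C)(C)OO
Why: Selenium dioxide allylic oxidation (ene reaction, then 2,3-shift) is known to oxidize the C3 methylene next to the C4(15) alkene in this ring system; oxygen should arrive on the convex α face, and this center is removed in the next step.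

Step 13
Reactants: 19 allylic alcohol
Product: 20 8β-(TBSO)-dehydrozaluzanin C (8β-(TBSO)-3-oxoguaia-4(15),10(14),11(13)-trien-12,6α-olide)
Conditions: Dess–Martin periodinane, CH2Cl2, rt
Reagents that add atoms: none

Why: Dess–Martin oxidation of the allylic alcohol gives the cross-conjugated enone under neutral conditions without touching the methylene lactone.

Step 14
Reactants: 14 keto lactone
Product: 21 8β-hydroxy-10-oxo-13,14-dinorguai-4(15)-en-12,6α-olide
Conditions: HF·pyridine, THF, 0 °C → rt
Reagents that add atoms: none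

Why: Fluoride-mediated desilylation under weakly acidic conditions frees the β-hydroxy ketone without retro-aldol cleavage or lactone migration.

Step 15
Reactants: 21 β-hydroxy ketone
Product: 23 10-oxo-13,14-dinorguaia-4(15),8-dien-12,6α-olide, via mesylate 22 (not isolated)
Conditions: MsCl, Et3N, CH2Cl2, 0 °C → rt
Reagents that add atoms: none

Why: Mesylation and E1cB elimination through the C9 enolate remove the C8 oxygen as the conjugated C8=C9 enone; mild amine base leaves C1 and C7 untouched.

Step 16
Reactants: 23 enone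
Product: 24 10-oxo-13,14-dinorguai-4(15)-en-12,6α-olide
Conditions: [(Ph3P)CuH]6 (0.4 equiv), wet toluene, rt
Reagents that add atoms: none

Why: Copper hydride conjugate reduction saturates only the enone, sparing the isolated exocyclic alkene and the saturated lactone; C8 and C9 become methylenes, so no stereocenter is formed.

Step 17
Reactants: 24 keto lactone
Product: 25 13-norguaia-4(15),10(14)-dien-12,6α-olide
Conditions: Zn, CH2Br2, TiCl4, THF/CH2Cl2, 0 °C → rt
Reagents that add atoms: dibromomethane, BrCBr
Why: Takai–Lombardo methylenation of the enolizable ketone without epimerization at C1.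

Step 18
Reactants: 25 diene lactone
Product: 28 dehydrocostus lactone, via Mannich base 26 (not isolated), via trimethylammonium iodide 27 (not isolated)
Conditions: LiN(i-Pr)2, THF, −78 °C; Me2N=CH2 I (Eschenmoser's salt), −78 °C → rt; then MeI, MeOH, rt; then aq NaHCO3, CH2Cl2
Reagents that add atoms: dimethylmethylideneammonium iodide, C=[N+](C)C.[I-]
Why: Enolate Mannich reaction, quaternization and Hofmann-type elimination give the α-methylene lactone; the temporary C11 center (drawn β) is destroyed.

Step 19
Reactants: 28 dehydrocostus lactone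
Product: 29 3-epizaluzanin C (3α-hydroxy)
Conditions: SeO2 (cat.), t-BuOOH, CH2Cl2, rt
Reagents that add atoms: tert-butyl hydroperoxide, CC(C)(C)OO
Why: Selenium dioxide allylic oxidation at C3 from the convex α face, the known behaviour of this triene lactone; the carbinol center is removed next.

Step 20
Reactants: 29 3-epizaluzanin C
Product: 30 dehydrozaluzanin C
Conditions: Dess–Martin periodinane, CH2Cl2, rt
Reagents that add atoms: none

Why: Neutral oxidation of the allylic alcohol to the enone that serves as dienophile.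

Step 21
Reactants: 20 8β-(TBSO)-dehydrozaluzanin C
Product: 31 3,8β-bis(TBSO)-guaia-2,4(15),10(14),11(13)-tetraen-12,6α-olide (silyl dienol ether)
Conditions: TBSOTf, Et3N, CH2Cl2, 0 °C
Reagents that add atoms: tert-butyldimethylsilyl trifluoromethanesulfonate, CC(C)(C)[Si](C)(C)OS(=O)(=O)C(F)(F)F
Why: Soft enolization and O-silylation can only go toward C2, because C4 is already sp2, and give the substrate for the Saegusa–Ito oxidation.

Step 22
Reactants: 31 silyl dienol ether; 30 dehydrozaluzanin C
Product: 34 8-O-TBS ether of the target, via tetraenone 32 (not isolated), via unconjugated cycloadduct 33 (not isolated)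
Conditions: 30 (3 equiv), Pd(OAc)2 (1.1 equiv), MeCN, rt, argon; then Et3N (cat.), rt
Reagents that add atoms: none

Why: Saegusa–Ito oxidation gives the C1=C2 enone whose diene C2=C1–C10=C14 adds to the C4′=C15′ enone methylene of 30 in an intermolecular Diels–Alder reaction with ortho regiochemistry (C2–C4′, C14–C15′), the diene approaching the convex α face of the cyclopentanone away from its seven-membered ring, which sets the spiro center C4′; amine-mediated tautomerization through the dienol then moves the alkene to C1=C2, and protonation at C10 under equilibrating conditions is expected to give 10β-H.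

Step 23
Reactants: 34 8-O-TBS ether of the target
Product: 35 CNP0200944.1 (target)
Conditions: HF·pyridine, pyridine/THF, 0 °C → rt
Reagents that add atoms: none

Why: Buffered fluoride desilylation frees the 8β-hydroxyl without base, so neither conjugate addition to the methylene lactones nor lactone migration to O8 is expected.

**Compound list**

1 | 4-(trimethylsilyl)but-3-yn-1-ol | C[Si](C)(C)C#CCCO | starting material
2 | 4-(trimethylsilyl)but-3-yn-1-yl trifluoromethanesulfonate | C[Si](C)(C)C#CCCOS(=O)(=O)C(F)(F)F | intermediate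
3 | 8-oxabicyclo[3.2.1]oct-6-en-3-one (meso) | O=C1C[C@H]2C=C[C@H](O2)C1 | starting material
4 | 2-[4-(trimethylsilyl)but-3-ynyl]-8-oxabicyclo[3.2.1]oct-6-en-3-one, chain axial and syn to the oxygen bridge (C1 β) | O=C1[C@H](CCC#C[Si](C)(C)C)[C@H]2C=C[C@H](O2)C1 | intermediate
5 | ethylene ketal of 4 (dioxolane at C10) | O1CCOC12[C@H](CCC#C[Si](C)(C)C)[C@H]3C=C[C@H](O3)C2 | intermediate
6 | (1,3-dioxolan-2-ylmethyl)magnesium bromide | Br[Mg]CC1OCCO1 | starting material
7 | cyclohept-5-ene with 1β-[4-(trimethylsilyl)but-3-ynyl], 7β-(1,3-dioxolan-2-ylmethyl), 8β-OH, C10 ethylene ketal | O1CCOC12[C@H](CCC#C[Si](C)(C)C)C=C[C@H](CC3OCCO3)[C@H](O)C2 | intermediate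
8 | as 7 with terminal alkyne (1β-but-3-ynyl) | O1CCOC12[C@H](CCC#C)C=C[C@H](CC3OCCO3)[C@H](O)C2 | intermediate
9 | 8-O-TBS ether of 8 | O1CCOC12[C@H](CCC#C)C=C[C@H](CC3OCCO3)[C@H](O[Si](C)(C)C(C)(C)C)C2 | intermediate
10 | collidinium N,O-acetal triflate from the aldehyde-derived dioxolane of 9 (both epimers at the N,O-acetal carbon) | O1CCOC12[C@H](CCC#C)C=C[C@H](CC(OCCO[Si](CC)(CC)CC)[n+]3c(C)cc(C)cc3C)[C@H](O[Si](C)(C)C(C)(C)C)C2.[O-]S(=O)(=O)C(F)(F)F | intermediate
11 | aldehyde: 7β-(2-oxoethyl), 1β-but-3-ynyl, 8β-OTBS, C5=C6, C10 ethylene ketal | O1CCOC12[C@H](CCC#C)C=C[C@H](CC=O)[C@H](O[Si](C)(C)C(C)(C)C)C2 | intermediate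
12 | enyne acid: 7β-(carboxymethyl), 1β-but-3-ynyl, 8β-OTBS, C5=C6, C10 ethylene ketal | O1CCOC12[C@H](CCC#C)C=C[C@H](CC(=O)O)[C@H](O[Si](C)(C)C(C)(C)C)C2 | intermediate
13 | 8β-(TBSO)-10,10-ethylenedioxy-13,14-dinorguai-4(15)-en-12,6α-olide (1α-H, 5α-H, 6β-H, 7α-H) | C=C1CC[C@H]2C4(OCCO4)C[C@@H](O[Si](C)(C)C(C)(C)C)[C@H]3CC(=O)O[C@@H]3[C@H]21 | intermediate
14 | 8β-(TBSO)-10-oxo-13,14-dinorguai-4(15)-en-12,6α-olide | C=C1CC[C@H]2C(=O)C[C@@H](O[Si](C)(C)C(C)(C)C)[C@H]3CC(=O)O[C@@H]3[C@H]21 | intermediate
15 | 8β-(TBSO)-13-norguaia-4(15),10(14)-dien-12,6α-olide | C=C1CC[C@H]2C(=C)C[C@@H](O[Si](C)(C)C(C)(C)C)[C@H]3CC(=O)O[C@@H]3[C@H]21 | intermediate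
16 | 11α-(dimethylaminomethyl) derivative of 15 (Mannich base) | C=C1CC[C@H]2C(=C)C[C@@H](O[Si](C)(C)C(C)(C)C)[C@H]3[C@H](CN(C)C)C(=O)O[C@@H]3[C@H]21 | intermediate
17 | trimethylammonium iodide of 16 | C=C1CC[C@H]2C(=C)C[C@@H](O[Si](C)(C)C(C)(C)C)[C@H]3[C@H](C[N+](C)(C)C)C(=O)O[C@@H]3[C@H]21.[I-] | intermediate
18 | 8β-(TBSO)-dehydrocostus lactone (8β-(TBSO)-guaia-4(15),10(14),11(13)-trien-12,6α-olide) | C=C1CC[C@H]2C(=C)C[C@@H](O[Si](C)(C)C(C)(C)C)[C@H]3C(=C)C(=O)O[C@@H]3[C@H]21 | intermediate
19 | 3α-hydroxy-8β-(TBSO)-dehydrocostus lactone | C=C1[C@H](O)C[C@H]2C(=C)C[C@@H](O[Si](C)(C)C(C)(C)C)[C@H]3C(=C)C(=O)O[C@@H]3[C@H]21 | intermediate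
20 | 8β-(TBSO)-dehydrozaluzanin C | C=C1C(=O)C[C@H]2C(=C)C[C@@H](O[Si](C)(C)C(C)(C)C)[C@H]3C(=C)C(=O)O[C@@H]3[C@H]21 | intermediate
21 | 8β-hydroxy-10-oxo-13,14-dinorguai-4(15)-en-12,6α-olide | C=C1CC[C@H]2C(=O)C[C@@H](O)[C@H]3CC(=O)O[C@@H]3[C@H]21 | intermediate
22 | 8β-methanesulfonate of 21 | C=C1CC[C@H]2C(=O)C[C@@H](OS(C)(=O)=O)[C@H]3CC(=O)O[C@@H]3[C@H]21 | intermediate
23 | 10-oxo-13,14-dinorguaia-4(15),8-dien-12,6α-olide | C=C1CC[C@H]2C(=O)C=C[C@H]3CC(=O)O[C@@H]3[C@H]21 | intermediate
24 | 10-oxo-13,14-dinorguai-4(15)-en-12,6α-olide | C=C1CC[C@H]2C(=O)CC[C@H]3CC(=O)O[C@@H]3[C@H]21 | intermediate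
25 | 13-norguaia-4(15),10(14)-dien-12,6α-olide | C=C1CC[C@H]2C(=C)CC[C@H]3CC(=O)O[C@@H]3[C@H]21 | intermediate
26 | 11β-(dimethylaminomethyl) derivative of 25 (Mannich base) | C=C1CC[C@H]2C(=C)CC[C@H]3[C@@H](CN(C)C)C(=O)O[C@@H]3[C@H]21 | intermediate
27 | trimethylammonium iodide of 26 | C=C1CC[C@H]2C(=C)CC[C@H]3[C@@H](C[N+](C)(C)C)C(=O)O[C@@H]3[C@H]21.[I-] | intermediate
28 | dehydrocostus lactone (guaia-4(15),10(14),11(13)-trien-12,6α-olide; 1α-H, 5α-H, 6β-H, 7α-H) | C=C1CC[C@H]2C(=C)CC[C@H]3C(=C)C(=O)O[C@@H]3[C@H]21 | intermediate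
29 | 3-epizaluzanin C (3α-hydroxydehydrocostus lactone) | C=C1[C@H](O)C[C@H]2C(=C)CC[C@H]3C(=C)C(=O)O[C@@H]3[C@H]21 | intermediate
30 | dehydrozaluzanin C (3-oxoguaia-4(15),10(14),11(13)-trien-12,6α-olide) | C=C1C(=O)C[C@H]2C(=C)CC[C@H]3C(=C)C(=O)O[C@@H]3[C@H]21 | intermediate
31 | 3,8β-bis(TBSO)-guaia-2,4(15),10(14),11(13)-tetraen-12,6α-olide | C=C1C(O[Si](C)(C)C(C)(C)C)=C[C@H]2C(=C)C[C@@H](O[Si](C)(C)C(C)(C)C)[C@H]3C(=C)C(=O)O[C@@H]3[C@H]21 | intermediate
32 | 8β-(TBSO)-3-oxoguaia-1,4(15),10(14),11(13)-tetraen-12,6α-olide | C=C1C(=O)C=C2C(=C)C[C@@H](O[Si](C)(C)C(C)(C)C)[C@H]3C(=C)C(=O)O[C@@H]3[C@H]21 | intermediate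
33 | Diels–Alder adduct with C1=C10 alkene, bonds C2–C4′ and C14–C15′, H2 β, C4′ spiro with C2 on its α face | C=C1C(=O)[C@H]2C3=C(CC[C@]24C(=O)C[C@H]2C(=C)CC[C@H]5C(=C)C(=O)O[C@@H]5[C@H]24)C[C@@H](O[Si](C)(C)C(C)(C)C)[C@H]2C(=C)C(=O)O[C@@H]2[C@@H]13 | intermediate
34 | 8-O-TBS ether of the target (C1=C2 enone, 10β-H) | C=C1C(=O)C2=C3[C@H](CC[C@]24C(=O)C[C@H]2C(=C)CC[C@H]5C(=C)C(=O)O[C@@H]5[C@H]24)C[C@@H](O[Si](C)(C)C(C)(C)C)[C@H]2C(=C)C(=O)O[C@@H]2[C@@H]13 | intermediate
35 | CNP0200944.1 | C=C1C(=O)C2=C3[C@H](CC[C@]24C(=O)C[C@H]2C(=C)CC[C@H]5C(=C)C(=O)O[C@@H]5[C@H]24)C[C@@H](O)[C@H]2C(=C)C(=O)O[C@@H]2[C@@H]13 | target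

**Step count and risks**

Total step count: 23. Longest linear sequence: 18 steps (steps 1–9, 14–20, 22, 23).

Steps most likely to fail:

Step 8 (Proposed new method). What may go wrong: the tethered acid may fail to reach C6 from the α face in time, so that the gold carbene undergoes skeletal rearrangement or is captured on the wrong face. Fallback from 12, returning at 13: ring closure and lactonization are separated. The acid is esterified (TMSCHN2, MeOH/toluene) to the methyl ester F1. This is submitted to the known gold-catalysed hydroxycyclization of 1,6-enynes with water as external nucleophile (same gold catalyst, wet dioxane, rt), where the untethered nucleophile adds anti at C6 to give the 6α-hydroxy ester F2. Acyl–oxygen lactonization (PPTS, toluene, 60 °C) then gives 13.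

Step 4. What may go wrong: slow transfer of the functionalized alkyl group from zinc with β-hydride loss, or carbometalation with the alkyl group entering at C6, which opens the other C–O bond. Fallback from 5, returning at 11: the nucleophile and the mechanism are changed to an uncatalysed, oxygen-directed syn SN2′ opening with vinyllithium (Et2O, TMEDA, 0 °C), lithium sitting on the less hindered C8 side of the bridge oxygen and delivering vinyl to C7, to give the vinyl carbinol F3. Silylation (TBSOTf, 2,6-lutidine) gives the silyl ether F4. 9-BBN, then NaBO3, hydroborates only the monosubstituted vinyl group to give the primary alcohol F5. K2CO3/MeOH removes the alkynyl silane to give the alkynol F6, and Dess–Martin oxidation gives 11.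

Step 22. What may go wrong: self-dimerization or polymerization of the transient tetraenone may outrun the cross-cycloaddition, and kinetic protonation at C10 may occur on the wrong face. Fallback from 31, returning at 34: the diene is released slowly and without palladium. PhSeCl (CH2Cl2, −78 °C) converts 31 into the 2α-phenylselanyl ketone F7. Oxidation with H2O2/pyridine at 0 °C in the presence of excess 30 gives 32 by selenoxide syn-elimination (the selenoxide is cis to H1), which is trapped as 33. DBU then equilibrates through the dienolate to the conjugated enone under thermodynamic control at C10, giving 34.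

**Further compounds**

F1 | step 8 | methyl ester of 12 | O1CCOC12[C@H](CCC#C)C=C[C@H](CC(=O)OC)[C@H](O[Si](C)(C)C(C)(C)C)C2
F2 | step 8 | methyl 8β-(TBSO)-6α-hydroxy-10,10-ethylenedioxy-13,14-dinorguai-4(15)-en-12-oate (1α-H, 5α-H, 6β-H, 7α-H) | C=C1CC[C@H]2C4(OCCO4)C[C@@H](O[Si](C)(C)C(C)(C)C)[C@@H](CC(=O)OC)[C@H](O)[C@H]21
F3 | step 4 | vinyl carbinol: cyclohept-5-ene with 1β-[4-(trimethylsilyl)but-3-ynyl], 7β-vinyl, 8β-OH, C10 ethylene ketal | O1CCOC12[C@H](CCC#C[Si](C)(C)C)C=C[C@H](C=C)[C@H](O)C2
F4 | step 4 | 8-O-TBS ether of F3 | O1CCOC12[C@H](CCC#C[Si](C)(C)C)C=C[C@H](C=C)[C@H](O[Si](C)(C)C(C)(C)C)C2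
F5 | step 4 | primary alcohol: 7β-(2-hydroxyethyl) analogue of F4 | O1CCOC12[C@H](CCC#C[Si](C)(C)C)C=C[C@H](CCO)[C@H](O[Si](C)(C)C(C)(C)C)C2
F6 | step 4 | alkynol: F5 with terminal alkyne | O1CCOC12[C@H](CCC#C)C=C[C@H](CCO)[C@H](O[Si](C)(C)C(C)(C)C)C2
F7 | step 22 | 2α-phenylselanyl-8β-(TBSO)-dehydrozaluzanin C | C=C1C(=O)[C@H]([Se]c4ccccc4)[C@H]2C(=C)C[C@@H](O[Si](C)(C)C(C)(C)C)[C@H]3C(=C)C(=O)O[C@@H]3[C@H]21
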